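Readings and results stem from a simulated flask for substances that don't exist; noise was put on by code.

Of the 0.250 M of target I charged into Friday's flask, 72.7% showed as a lead over Saturday's flask at 57 min: Friday's flask held the same substrate and coupling partner as Saturday's, and its last reading was above Saturday's by 0.182 M. So target did not simply pile up in these flasks; it was being lost. Monday's flask, with twice the partner of Saturday's, ended lower than Saturday's, so I took the loss to grow with [coupling partner]. I kept one number, the loss constant, the fraction of target lost per minute per molar of partner charged: 0.00373 M⁻¹ min⁻¹.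

| flask | substrate | coupling partner | target | time |
|---|---|---|---|---|
| Saturday's | 0.500 M | 1.50 M |  |  |
| Sunday's | 0.200 M | 1.20 M |  |  |
| Friday's | 0.500 M | 1.50 M | 0.250 M |  |
| Monday's | 0.500 M | 3.00 M |  |  |
| Wednesday's | 0.500 M | 5.20 M |  | 57 min |

| run | time / min | [target] / M |
|---|---|---|
| Saturday's run | 2.3 | 0.0122 |
| Saturday's run | 3.6 | 0.0178 |
| Saturday's run | 5.7 | 0.0341 |
| Saturday's run | 9.1 | 0.0500 |
| Saturday's run | 14 | 0.0688 |
| Saturday's run | 23 | 0.0931 |
| Saturday's run | 36 | 0.1207 |
| Saturday's run | 57 | 0.1382 |
| Sunday's run | 2.3 | 0.0063 |
| Sunday's run | 3.6 | 0.0057 |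
| Sunday's run | 5.7 | 0.0135 |
| Sunday's run | 9.1 | 0.0174 |
| Sunday's run | 14 | 0.0284 |
| Sunday's run | 23 | 0.0361 |
| Sunday's run | 36 | 0.0448 |
| Sunday's run | 57 | 0.0549 |
| Friday's run | 2.3 | 0.2594 |
| Friday's run | 3.6 | 0.2665 |
| Friday's run | 5.7 | 0.2717 |
| Friday's run | 9.1 | 0.2879 |
| Friday's run | 14 | 0.2989 |
| Friday's run | 23 | 0.3121 |
| Friday's run | 36 | 0.3196 |
| Friday's run | 57 | 0.3200 |
| Monday's run | 2.3 | 0.0143 |
| Monday's run | 3.6 | 0.0271 |
| Monday's run | 5.7 | 0.0381 |
| Monday's run | 9.1 | 0.0585 |
| Monday's run | 14 | 0.0719 |
| Monday's run | 23 | 0.1009 |
| Monday's run | 36 | 0.1205 |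
| Monday's run | 57 | 0.1133 |

(each reading ± 0.002 M)

- Overall: substrate + coupling partner -> target.
- Constant volume, constant temperature.
- A reading of a species includes what of it is bound.
- "The second partner" is coupling partner.
- An order is taken over about fifteen percent of the charge, up and down.

* apparent order in [coupling partner] of the starting rate, round the charge of the Saturday's run (the rate where two percent of its substrate have turned into target)
* apparent order in [substrate] of the starting rate, round the charge of the Saturday's run (the rate where two percent of its substrate have turned into target) (one fixed amount of target, the same in the runs compared)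
* target in the Wednesday's run at 57 min, as a share of the substrate charged

I left this note for whoever took over the bench. Wednesday's flask held 0.500 M substrate in 5.20 M partner. Counting the partner charged, and not what of it was free, I estimated the loss in Wednesday's flask at 0.0194 min⁻¹, a pseudo-first-order constant, higher than the same estimate for Saturday's flask. On that estimate, the first target made in Wednesday's flask kept 33.1% by 57 min, and later target more. I wrote: add no partner, and read the flask at 57 min. My reckoning gave that kept share, not a yield.

The forecast gave 0.42 for the order in partner, 0.97 for the order in substrate and 19% for Wednesday's flask; in its words, “death rises faster, so the plateau falls”.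

The flask gave 0.49, 0.97 and 15.5%.

    substrate + coupling partner → target (0.02352 M⁻¹ min⁻¹)
    substrate + coupling partner → side product (0.03390 M⁻¹ min⁻¹)
    target + coupling partner → side product (0.005178 M⁻¹ min⁻¹)
    substrate + coupling partner ⇌ idle substrate-reagent adduct, settled at all times (1.060 M⁻¹)

Wednesday's flask stood low because of the path from target and partner to side product: the same run without that path reaches 37.8% instead of 15.5%. So 41.0% of the target stayed, more than the 33.1% that my estimate with the loss constant 0.00373 M⁻¹ min⁻¹ gave for the first target made. In Monday's flask the same constant, at the mean of the last two readings, gave an estimated loss of 0.00131 M min⁻¹, while those readings fell by 3.43 × 10⁻⁴ M min⁻¹.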